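Assumption: the target has no stereocentre or other stereogenic element, so it is a single achiral compound and no step needs stereocontrol. Glyoxal 5 is drawn as the free keto-aldehyde, although it is handled as its hydrate.

## Retrosynthetic overview

1. Target 9 comes from 8 by chelation-directed cleavage of the 5-O-methyl ether; no ring is touched.
2. The pyranone (C ring) is the only ring built and it is built last, by cyclodehydration of ketol 7; rings A and B are bought as benzenoid units.
3. Ketol 7 comes from the C2–C3 bond: the CHO carbon of B-ring aldehyde 6, turned into an acyl anion equivalent by a carbene, adds to the CHO carbon of A-ring arylglyoxal 5.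
4. Glyoxal 5 comes from acetophenone 4 by methyl-ketone oxidation; 4 comes from 3,4,5-trimethoxyphenol 1 by C-acetylation, bromination and copper-catalysed methoxylation.

## Route

Step 1
Reactants: 1 3,4,5-trimethoxyphenol
Product: 2 1-(6-hydroxy-2,3,4-trimethoxyphenyl)ethanone
Conditions: Ac2O (1.1 equiv), BF3·OEt2 (solvent), 80 °C; then H2O
Reagents that add atoms: acetic anhydride, CC(=O)OC(C)=O
Why: BF3-promoted Friedel–Crafts C-acetylation at the only kind of free ring position (ortho to OH, C2 ≡ C6), the chelated ortho-hydroxy ketone being deactivated towards a second acylation.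

Step 2
Reactants: 2 1-(6-hydroxy-2,3,4-trimethoxyphenyl)ethanone
Product: 3 1-(3-bromo-2-hydroxy-4,5,6-trimethoxyphenyl)ethanone
Conditions: NBS (1.05 equiv), MeCN, 0 °C → rt
Reagents that add atoms: N-bromosuccinimide, O=C1CCC(=O)N1Br
Why: Electrophilic aromatic bromination at the single remaining ring C–H, which is ortho to OH and para to OMe; without acid or radical initiator the acetyl CH3 is left alone.

Step 3
Reactants: 3 1-(3-bromo-2-hydroxy-4,5,6-trimethoxyphenyl)ethanone
Product: 4 1-(2-hydroxy-3,4,5,6-tetramethoxyphenyl)ethanone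
Conditions: NaOMe (5 equiv, 25% in MeOH), CuBr (20 mol%), DMF, 110 °C; then aq. HCl
Reagents that add atoms: sodium methoxide, C[O-].[Na+]
Why: Ullmann-type copper-catalysed methoxylation of the aryl bromide, which tolerates (and is helped by) the neighbouring phenoxide, as in the bromovanillin-to-syringaldehyde conversion.

Step 4
Reactants: 4 1-(2-hydroxy-3,4,5,6-tetramethoxyphenyl)ethanone
Product: 5 2-(2-hydroxy-3,4,5,6-tetramethoxyphenyl)-2-oxoacetaldehyde (isolated as the hydrate)
Conditions: SeO2 (1.3 equiv), 1,4-dioxane–H2O (20:1), 100 °C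
Reagents that add atoms: selenium dioxide, O=[Se]=O
Why: Riley oxidation of the aryl methyl ketone to the arylglyoxal; the ring has no free C–H and no benzylic C–H, so the acetyl CH3 is the only site for enol-selenation.

Step 5
Reactants: 5 2-(2-hydroxy-3,4,5,6-tetramethoxyphenyl)-2-oxoacetaldehyde; 6 2,5-dihydroxybenzaldehyde
Product: 8 2-(2,5-dihydroxyphenyl)-3-hydroxy-5,6,7,8-tetramethoxy-4H-chromen-4-one, via crossed-benzoin ketol 7 (not isolated)
Conditions: 6 (1.3 equiv), 2-(pentafluorophenyl)-6,7-dihydro-5H-pyrrolo[2,1-c][1,2,4]triazol-2-ium BF4 (15 mol%), i-Pr2NEt (20 mol%), 4 Å MS, THF, 40 °C, Ar, 5 added over 4 h; then AcOH, p-TsOH (10 mol%), 70 °C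
Reagents that add atoms: none
Why: Proposed new method: the carbene converts the CHO carbon of 6 into a nucleophilic Breslow enaminol (acyl anion equivalent) that adds to the unhindered, ketone-activated CHO carbon of 5 in a crossed benzoin reaction, joining two carbonyl carbons as C2–C3 (closest known reaction: NHC-catalysed crossed benzoin of aldehydes with activated carbonyl acceptors such as α-keto esters); the reverse donor/acceptor pairing gives a tautomer that reaches the same ketol 7 through the enediol, and acid then closes the A-ring phenol onto the less hindered B-ring ketone and dehydrates to the aromatic pyranone, as in the last stage of known 2-hydroxy-1,3-diketone-to-flavonol cyclisations, which removes the only (racemic) stereocentre.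

Step 6
Reactants: 8 2-(2,5-dihydroxyphenyl)-3-hydroxy-5,6,7,8-tetramethoxy-4H-chromen-4-one
Product: 9 2-(2,5-dihydroxyphenyl)-3,5-dihydroxy-6,7,8-trimethoxy-4H-chromen-4-one
Conditions: BCl3 (1 M in CH2Cl2, 6 equiv), CH2Cl2, −20 → 0 °C; then H2O/MeOH
Reagents that add atoms: none
Why: Chelation-directed Lewis-acid cleavage of an aryl methyl ether: boron bound to the C4 carbonyl delivers chloride only to the peri 5-OMe, the 6-, 7- and 8-OMe groups having no chelating neighbour, while the three free OH groups merely form borates that hydrolyse on work-up.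

## Compound list

1 | 3,4,5-trimethoxyphenol | COc1cc(O)cc(OC)c1OC | starting material
2 | 1-(6-hydroxy-2,3,4-trimethoxyphenyl)ethanone | CC(=O)c1c(O)cc(OC)c(OC)c1OC | intermediate
3 | 1-(3-bromo-2-hydroxy-4,5,6-trimethoxyphenyl)ethanone | CC(=O)c1c(O)c(Br)c(OC)c(OC)c1OC | intermediate
4 | 1-(2-hydroxy-3,4,5,6-tetramethoxyphenyl)ethanone | CC(=O)c1c(O)c(OC)c(OC)c(OC)c1OC | intermediate
5 | 2-(2-hydroxy-3,4,5,6-tetramethoxyphenyl)-2-oxoacetaldehyde | O=CC(=O)c1c(O)c(OC)c(OC)c(OC)c1OC | intermediate
6 | 2,5-dihydroxybenzaldehyde | O=Cc1cc(O)ccc1O | starting material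
7 | 1-(2,5-dihydroxyphenyl)-2-hydroxy-3-(2-hydroxy-3,4,5,6-tetramethoxyphenyl)propane-1,3-dione (racemic, not isolated) | O=C(c1cc(O)ccc1O)C(O)C(=O)c1c(O)c(OC)c(OC)c(OC)c1OC | intermediate
8 | 2-(2,5-dihydroxyphenyl)-3-hydroxy-5,6,7,8-tetramethoxy-4H-chromen-4-one | COc1c(OC)c(OC)c2c(=O)c(O)c(-c3cc(O)ccc3O)oc2c1OC | intermediate
9 | 2-(2,5-dihydroxyphenyl)-3,5-dihydroxy-6,7,8-trimethoxy-4H-chromen-4-one | COc1c(OC)c(O)c2c(=O)c(O)c(-c3cc(O)ccc3O)oc2c1OC | target

## Step count

Total steps: 6. Longest linear sequence: 6 (1 → 2 → 3 → 4 → 5 → 8 → 9; aldehyde 6 is bought).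

## Steps most likely to fail, with fallbacks

**Step 5 (highest risk).** Three things can go wrong. The free phenols of 6 buffer the base and make the aldehyde a sluggish carbene acceptor. The glyoxal can self-condense. The B-ring 2-OH can close onto the A-ring ketone and give the isomeric 6-hydroxyflavonol. The fallback sets out from 6 (5 is used unchanged) and comes back to the route at 9. Aldehyde 6 is benzylated (BnBr, K2CO3, DMF) to 2,5-bis(benzyloxy)benzaldehyde F1. The same carbene-catalysed crossed benzoin of F1 with 5 (triazolium salt, cat. DBU, THF) gives 1-[2,5-bis(benzyloxy)phenyl]-2-hydroxy-3-(2-hydroxy-3,4,5,6-tetramethoxyphenyl)propane-1,3-dione F2, which is not isolated. Only the A-ring phenol is free in it, so acid closure can give only 2-[2,5-bis(benzyloxy)phenyl]-3-hydroxy-5,6,7,8-tetramethoxy-4H-chromen-4-one F3. BCl3 with pentamethylbenzene (CH2Cl2, −78 → 0 °C) then removes both benzyl ethers and the 5-O-methyl group in one operation to give 9. This costs one extra step off the longest line.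

**Step 4.** SeO2 may over-oxidise the electron-rich phenolic ring or leave selenium residues, and the glyoxal hydrate is awkward to purify. The fallback sets out from 4 and comes back at 5. Claisen nitrosation of the methyl ketone (n-BuONO, NaOEt, EtOH, 0 °C) gives crystalline (2E)-2-(hydroxyimino)-1-(2-hydroxy-3,4,5,6-tetramethoxyphenyl)ethan-1-one F4 without any oxidant that can attack the ring. Transoximation with aqueous formaldehyde/HCl then releases 5.

**Step 6.** The three free OH groups tie up BCl3, the 3-O-borate chelate at the C4 carbonyl may blunt the peri-selectivity, and a second cleavage at C6 is possible. The fallback sets out from 4 and comes back at 9, with the demethylation moved ahead of the ring construction. BCl3 (1.2 equiv, CH2Cl2, 0 °C) on 4 cleaves only the methoxy group ortho to the acetyl and gives 1-(2,6-dihydroxy-3,4,5-trimethoxyphenyl)ethanone F5. Riley oxidation gives 2-(2,6-dihydroxy-3,4,5-trimethoxyphenyl)-2-oxoacetaldehyde F6. The carbene-catalysed crossed benzoin with 6 gives 1-(2,5-dihydroxyphenyl)-3-(2,6-dihydroxy-3,4,5-trimethoxyphenyl)-2-hydroxypropane-1,3-dione F7, which is not isolated. Because the A ring is now symmetric, either of its two OH groups closes to the same product on acid cyclodehydration, which is 9 directly.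

## Further compounds

F1 | step 5 | 2,5-bis(benzyloxy)benzaldehyde | O=Cc1cc(OCc2ccccc2)ccc1OCc1ccccc1
F2 | step 5 | 1-[2,5-bis(benzyloxy)phenyl]-2-hydroxy-3-(2-hydroxy-3,4,5,6-tetramethoxyphenyl)propane-1,3-dione | O=C(c1cc(OCc2ccccc2)ccc1OCc1ccccc1)C(O)C(=O)c1c(O)c(OC)c(OC)c(OC)c1OC
F3 | step 5 | 2-[2,5-bis(benzyloxy)phenyl]-3-hydroxy-5,6,7,8-tetramethoxy-4H-chromen-4-one | COc1c(OC)c(OC)c2c(=O)c(O)c(-c3cc(OCc4ccccc4)ccc3OCc3ccccc3)oc2c1OC
F4 | step 4 | (2E)-2-(hydroxyimino)-1-(2-hydroxy-3,4,5,6-tetramethoxyphenyl)ethan-1-one | COc1c(OC)c(OC)c(C(=O)/C=N/O)c(O)c1OC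
F5 | step 6 | 1-(2,6-dihydroxy-3,4,5-trimethoxyphenyl)ethanone | CC(=O)c1c(O)c(OC)c(OC)c(OC)c1O
F6 | step 6 | 2-(2,6-dihydroxy-3,4,5-trimethoxyphenyl)-2-oxoacetaldehyde | O=CC(=O)c1c(O)c(OC)c(OC)c(OC)c1O
F7 | step 6 | 1-(2,5-dihydroxyphenyl)-3-(2,6-dihydroxy-3,4,5-trimethoxyphenyl)-2-hydroxypropane-1,3-dione | O=C(c1cc(O)ccc1O)C(O)C(=O)c1c(O)c(OC)c(OC)c(OC)c1O
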